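**Retrosynthetic overview**

1. Numbering: ten-membered carbocycle C1–C10 with ring-cis C1=C10 (C10 carries CO2Me), C2–OH, C4–C5 oxirane (methyl on C4), γ-lactone O–C6/C7–C11(=C13H2)–C12(=O), C8 angelate, C9 acetate. The strategy rests on C9 being a carbinol carbon bonded directly to C10 of the cis acrylate. C9–C10 is therefore cut last: Ni/Cr coupling of a C9 aldehyde with a (Z)-2-iodoenoate (iodine cis to C2) closes the ten-membered ring.
2. The seco-aldehyde comes from a C6–C7 Barbier coupling of a C1–C6 epoxy aldehyde with a C7–C9/C11–C13 bromomethylacrylate whose ester is tied back to O9 as a δ-lactone. The tether locks the allyl metal in the E-crotyl form (trans lactone, correct C7/C8), and an acyl shift from O9 to O6 then frees the C9 hydroxyl.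
3. C1–C6: (S)-PMB glycidyl ether (C2) is opened by a (Z)-alkenyllithium (C4=C5), the iodoenoate is made by Wittig olefination, and C4/C5 are set by Sharpless epoxidation.
4. Ring order: oxirane (step 9), γ-lactone (step 14, through a transient dihydropyranone from the reagent of step 13), ten-membered ring (step 20); then acetylation and desilylation.

Key step: step 20

Assumption: 4, 13 and 14 are taken as purchasable; an open-chain γ-substituted 2-(bromomethyl)acrylate would react in its Z-crotyl form and give the cis lactone, which is why the ester of the allyl partner is tied back to O9. (TBS = tert-butyldimethylsilyl, TES = triethylsilyl, PMB = 4-methoxybenzyl.)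

**Route**

Step 1
Reactants: 1 but-2-yn-1-ol
Product: 2 (Z)-3-iodobut-2-en-1-ol
Conditions: Red-Al, THF, 0 °C → rt; then I2, −78 → 0 °C
Reagents that add atoms: iodine, II
Why: Hydroxyl-directed trans-hydroalumination places aluminium on C3 and iodinolysis with retention should give the (Z)-3-iodo allylic alcohol (hydroalumination–iodination of a propargylic alcohol).

Step 2
Reactants: 2 (Z)-3-iodobut-2-en-1-ol
Product: 3 (Z)-tert-butyl[(3-iodobut-2-en-1-yl)oxy]dimethylsilane
Conditions: TBSCl, imidazole, CH2Cl2, 0 °C → rt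
Reagents that add atoms: tert-butyldimethylsilyl chloride, CC(C)(C)[Si](C)(C)Cl
Why: Standard silylation of a primary alcohol.

Step 3
Reactants: 3 (Z)-tert-butyl[(3-iodobut-2-en-1-yl)oxy]dimethylsilane; 4 (S)-2-{[(4-methoxybenzyl)oxy]methyl}oxirane
Product: 5 (2S,4Z)-6-(TBS-oxy)-1-(PMB-oxy)-4-methylhex-4-en-2-ol
Conditions: t-BuLi (2 equiv), Et2O, −78 °C; then 4, BF3·OEt2, −78 °C
Reagents that add atoms: none
Why: Iodine–lithium exchange with retention of alkene geometry and BF3-assisted opening of the terminal epoxide at its CH2 (organolithium/BF3 epoxide opening) should join C3–C4 and carry the C2 stereocentre of 4 over unchanged.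

Step 4
Reactants: 5 (2S,4Z)-6-(TBS-oxy)-1-(PMB-oxy)-4-methylhex-4-en-2-ol
Product: 6 (2S,4Z)-2,6-bis(TBS-oxy)-1-(PMB-oxy)-4-methylhex-4-ene
Conditions: TBSCl, imidazole, DMF, rt
Reagents that add atoms: tert-butyldimethylsilyl chloride, CC(C)(C)[Si](C)(C)Cl
Why: Silylation of the secondary alcohol gives the C2 ether that is meant to last to the final step.

Step 5
Reactants: 6 (2S,4Z)-2,6-bis(TBS-oxy)-1-(PMB-oxy)-4-methylhex-4-ene
Product: 7 (2S,4Z)-2,6-bis(TBS-oxy)-4-methylhex-4-en-1-ol
Conditions: DDQ, CH2Cl2/pH 7 buffer, 0 °C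
Reagents that add atoms: none
Why: Oxidative PMB ether cleavage with DDQ should leave both silyl ethers and the trisubstituted alkene untouched.

Step 6
Reactants: 7 (2S,4Z)-2,6-bis(TBS-oxy)-4-methylhex-4-en-1-ol
Product: 8 (2S,4Z)-2,6-bis(TBS-oxy)-4-methylhex-4-enal
Conditions: Dess–Martin periodinane, NaHCO3, CH2Cl2, 0 °C → rt
Reagents that add atoms: none
Why: Buffered Dess–Martin oxidation should give the α-silyloxy aldehyde without epimerisation at C2.

Step 7
Reactants: 8 (2S,4Z)-2,6-bis(TBS-oxy)-4-methylhex-4-enal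
Product: 9 methyl (2Z,4S,6Z)-4,8-bis(TBS-oxy)-2-iodo-6-methylocta-2,6-dienoate
Conditions: Ph3P=C(I)CO2Me (preformed from Ph3P=CHCO2Me, I2, K2CO3), CH2Cl2, rt → 40 °C
Reagents that add atoms: methyl iodo(triphenylphosphoranylidene)acetate, COC(=O)C(I)=P(c1ccccc1)(c1ccccc1)c1ccccc1
Why: Wittig olefination with the stabilised α-iodo ylide should place the ester trans to the chain, i.e. iodine cis to C2 ((Z)-2-iodoenoate), the minor E isomer being removed by chromatography.

Step 8
Reactants: 9 methyl (2Z,4S,6Z)-4,8-bis(TBS-oxy)-2-iodo-6-methylocta-2,6-dienoate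
Product: 10 methyl (2Z,4S,6Z)-4-(TBS-oxy)-8-hydroxy-2-iodo-6-methylocta-2,6-dienoate
Conditions: HF·pyridine, pyridine, THF, 0 °C
Reagents that add atoms: none
Why: Buffered HF·pyridine should cleave the primary allylic TBS ether much faster than the hindered secondary one (selective desilylation).

Step 9
Reactants: 10 methyl (2Z,4S,6Z)-4-(TBS-oxy)-8-hydroxy-2-iodo-6-methylocta-2,6-dienoate
Product: 11 methyl (2Z,4S)-4-(TBS-oxy)-5-[(2R,3S)-3-(hydroxymethyl)-2-methyloxiran-2-yl]-2-iodopent-2-enoate
Conditions: Ti(OiPr)4, L-(+)-DET, t-BuOOH, 4 Å MS, CH2Cl2, −20 °C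
Reagents that add atoms: tert-butyl hydroperoxide, CC(C)(C)OO
Why: Sharpless asymmetric epoxidation with L-(+)-tartrate should deliver oxygen to the face of the Z-allylic alcohol that gives the (4R,5S)-epoxide (as nerol gives (2S,3R)-epoxynerol), by reagent control, while the electron-poor iodoacrylate does not react.

Step 10
Reactants: 11 methyl (2Z,4S)-4-(TBS-oxy)-5-[(2R,3S)-3-(hydroxymethyl)-2-methyloxiran-2-yl]-2-iodopent-2-enoate
Product: 12 methyl (2Z,4S)-4-(TBS-oxy)-5-[(2R,3R)-3-formyl-2-methyloxiran-2-yl]-2-iodopent-2-enoate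
Conditions: Dess–Martin periodinane, NaHCO3, CH2Cl2, 0 °C
Reagents that add atoms: none
Why: Buffered Dess–Martin oxidation of the epoxy alcohol should give the epoxy aldehyde (C6), to be used crude.

Step 11
Reactants: 13 (S)-but-3-ene-1,2-diol; 14 2-(bromomethyl)acrylic acid
Product: 15 (S)-2-hydroxybut-3-en-1-yl 2-(bromomethyl)acrylate
Conditions: DIC, DMAP (cat.), CH2Cl2, −20 °C
Reagents that add atoms: none
Why: Carbodiimide (Steglich) esterification at low temperature should acylate the primary hydroxyl of the diol in preference to the secondary allylic one.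

Step 12
Reactants: 15 (S)-2-hydroxybut-3-en-1-yl 2-(bromomethyl)acrylate
Product: 16 (S)-2-(triethylsilyloxy)but-3-en-1-yl 2-(bromomethyl)acrylate
Conditions: TESOTf, 2,6-lutidine, CH2Cl2, −78 °C
Reagents that add atoms: triethylsilyl trifluoromethanesulfonate, CC[Si](CC)(CC)OS(=O)(=O)C(F)(F)F
Why: Silyl triflate with a hindered base silylates the secondary alcohol without attacking the allylic bromide.

Step 13
Reactants: 16 (S)-2-(triethylsilyloxy)but-3-en-1-yl 2-(bromomethyl)acrylate
Product: 17 (S)-3-(bromomethyl)-5-(triethylsilyloxy)-5,6-dihydro-2H-pyran-2-one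
Conditions: Grubbs II (5 mol%), CH2Cl2 (5 mM), 40 °C
Reagents that add atoms: none
Why: Ring-closing metathesis between the vinyl group and the 1,1-disubstituted acrylate should close the six-membered unsaturated lactone, which holds C8 cis to the carbonyl C12.

Step 14
Reactants: 12 methyl (2Z,4S)-4-(TBS-oxy)-5-[(2R,3R)-3-formyl-2-methyloxiran-2-yl]-2-iodopent-2-enoate; 17 (S)-3-(bromomethyl)-5-(triethylsilyloxy)-5,6-dihydro-2H-pyran-2-one
Product: 19 (2S,4R,5S,6S,7S,8S)-6,12-olide with free 9-OH and 8-OTES (2-OTBS; 4,5-epoxide; C1=C10 iodoenoate), via δ-lactone adduct 18 (not isolated)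
Conditions: In powder, THF/H2O, rt; then PPTS (cat.), CH2Cl2, rt
Reagents that add atoms: none
Why: Indium-mediated Barbier (Dreiding–Schmidt-type) allylation in which the allylindium from 17 adds through C7 in a chair transition state: the lactone ring holds C8 cis to C12 (E-crotyl type, so C6–OH comes out anti to the C7–C8 bond), the aldehyde approaches anti to the C8 silyloxy group (sets C7) and on its Felkin–Anh face (C6 erythro to the epoxide), three preferences that point to the same isomer, after which the C6 alkoxide takes the acyl group from O9 (δ- to γ-lactone) and indium leaves the alkenyl iodide alone.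

Step 15
Reactants: 19 6,12-olide with 9-OH and 8-OTES
Product: 20 (2S,4R,5S,6S,7R,8S)-6,12-olide 8,9-diol
Conditions: HF·pyridine, pyridine, THF, 0 °C
Reagents that add atoms: none
Why: Buffered HF·pyridine should remove the triethylsilyl ether selectively while the secondary TBS ether at C2 stays (selective desilylation).

Step 16
Reactants: 20 6,12-olide 8,9-diol
Product: 21 (2S,4R,5S,6S,7R,8S)-6,12-olide with 9-OTES and free 8-OH
Conditions: TESCl, imidazole, CH2Cl2, −40 °C
Reagents that add atoms: triethylsilyl chloride, CC[Si](Cl)(CC)CC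
Why: The primary hydroxyl of the 1,2-diol is silylated faster than the hindered secondary one at low temperature (selective silylation).

Step 17
Reactants: 21 6,12-olide with 9-OTES and free 8-OH; 22 angelic acid
Product: 24 (2S,4R,5S,6S,7R,8S)-8-O-angeloyl 6,12-olide with 9-OTES, via mixed anhydride 23 (not isolated)
Conditions: 2,4,6-Cl3C6H2COCl, Et3N, toluene, rt; then 21, 70 °C
Reagents that add atoms: none
Why: Yamaguchi esterification through the mixed anhydride, run without DMAP, should acylate O8 without Z-to-E isomerisation of the angelate and without touching the C8 configuration.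

Step 18
Reactants: 24 8-O-angeloyl 6,12-olide with 9-OTES
Product: 25 (2S,4R,5S,6S,7R,8S)-8-O-angeloyl 6,12-olide 9-ol
Conditions: HF·pyridine, pyridine, THF, 0 °C
Reagents that add atoms: none
Why: The primary triethylsilyl ether is cleaved under buffered acidic fluoride conditions that keep the C2 TBS ether and should not promote acyl migration from O8 (selective desilylation).

Step 19
Reactants: 25 8-O-angeloyl 6,12-olide 9-ol
Product: 26 (2S,4R,5S,6S,7S,8S)-seco-aldehyde (C9 aldehyde; 8-O-angeloyl; 6,12-olide; 4,5-epoxide; 2-OTBS; (Z)-2-iodoenoate)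
Conditions: Dess–Martin periodinane, NaHCO3, CH2Cl2, 0 °C
Reagents that add atoms: none
Why: Buffered Dess–Martin oxidation should give the α-acyloxy aldehyde without epimerisation at C8 if it is used at once.

Step 20
Reactants: 26 seco-aldehyde
Product: 27 (2S,4R,5S,6S,7R,8S,9S)-ten-membered C9 alcohol (2-O-TBS, 9-deacetyl target)
Conditions: CrCl2 (10 equiv), NiCl2 (1 mol%), degassed DMSO, 2 mM, rt, syringe-pump addition of 26
Reagents that add atoms: none
Why: Nickel(0) formed in situ inserts into the electron-poor C10–I bond and passes the alkenyl group to chromium(III) with retention of alkene geometry, and the alkenylchromium adds to the C9 aldehyde, so no free carbanion arises at C10 and loss of the C2 or C9 oxygen or attack on the lactone, esters or epoxide is not expected. The closest known reaction type is the Nozaki–Hiyama–Kishi coupling of α-iodo enones and enoates with aldehydes, including its use in medium-ring and macrocyclic closures. The ten-membered ring C1–C10 closes in the 10-exo-trig mode (addition at the C9 carbonyl carbon, the oxygen staying outside the ring) under high dilution to hold back dimers. The new stereocentre C9 is set by the aldehyde face that the C10–Cr bond reaches in the cyclic transition state, which is governed by the adjacent C8 angelate (α-acyloxy aldehyde, chromium able to bridge the aldehyde and ester oxygens) and by the conformation imposed by the trans lactone and the cis C1=C10 bond. The step needs 8,9-syn (threo) addition, O9 trans to O8 on the ring, and retention of the iodide geometry so that C9 ends up cis to C2; the geometry is secured by the stereospecific Ni/Cr exchange, whereas the C9 face rests on the chelated, ring-constrained transition state and is the open point of the route.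

Step 21
Reactants: 27 ten-membered C9 alcohol
Product: 28 (2S,4R,5S,6S,7R,8S,9S)-9-O-acetyl-2-O-TBS target
Conditions: Ac2O, pyridine, DMAP (cat.), CH2Cl2, 0 °C
Reagents that add atoms: acetic anhydride, CC(=O)OC(C)=O
Why: Standard acetylation of the secondary allylic alcohol.

Step 22
Reactants: 28 9-O-acetyl-2-O-TBS target
Product: 29 CNP0278274.1 (target)
Conditions: HF·pyridine, pyridine, THF, 0 °C → rt
Reagents that add atoms: none
Why: Buffered acidic fluoride desilylation should free the C2 hydroxyl without acyl migration between O9 and O2 and without opening the epoxide.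

**Compound list**

1 | but-2-yn-1-ol | CC#CCO | starting material
2 | (Z)-3-iodobut-2-en-1-ol | C/C(I)=C/CO | intermediate
3 | (Z)-tert-butyl[(3-iodobut-2-en-1-yl)oxy]dimethylsilane | C/C(I)=C/CO[Si](C)(C)C(C)(C)C | intermediate
4 | (S)-2-{[(4-methoxybenzyl)oxy]methyl}oxirane | COc1ccc(COC[C@@H]2CO2)cc1 | starting material
5 | (2S,4Z)-6-(TBS-oxy)-1-(PMB-oxy)-4-methylhex-4-en-2-ol | COc1ccc(COC[C@@H](O)C/C(C)=C\CO[Si](C)(C)C(C)(C)C)cc1 | intermediate
6 | (2S,4Z)-2,6-bis(TBS-oxy)-1-(PMB-oxy)-4-methylhex-4-ene | COc1ccc(COC[C@@H](O[Si](C)(C)C(C)(C)C)C/C(C)=C\CO[Si](C)(C)C(C)(C)C)cc1 | intermediate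
7 | (2S,4Z)-2,6-bis(TBS-oxy)-4-methylhex-4-en-1-ol | OC[C@@H](O[Si](C)(C)C(C)(C)C)C/C(C)=C\CO[Si](C)(C)C(C)(C)C | intermediate
8 | (2S,4Z)-2,6-bis(TBS-oxy)-4-methylhex-4-enal | O=C[C@@H](O[Si](C)(C)C(C)(C)C)C/C(C)=C\CO[Si](C)(C)C(C)(C)C | intermediate
9 | methyl (2Z,4S,6Z)-4,8-bis(TBS-oxy)-2-iodo-6-methylocta-2,6-dienoate | COC(=O)/C(I)=C/[C@@H](O[Si](C)(C)C(C)(C)C)C/C(C)=C\CO[Si](C)(C)C(C)(C)C | intermediate
10 | methyl (2Z,4S,6Z)-4-(TBS-oxy)-8-hydroxy-2-iodo-6-methylocta-2,6-dienoate | COC(=O)/C(I)=C/[C@@H](O[Si](C)(C)C(C)(C)C)C/C(C)=C\CO | intermediate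
11 | methyl (2Z,4S)-4-(TBS-oxy)-5-[(2R,3S)-3-(hydroxymethyl)-2-methyloxiran-2-yl]-2-iodopent-2-enoate | OC[C@@H]1O[C@]1(C)C[C@H](O[Si](C)(C)C(C)(C)C)/C=C(\I)C(=O)OC | intermediate
12 | methyl (2Z,4S)-4-(TBS-oxy)-5-[(2R,3R)-3-formyl-2-methyloxiran-2-yl]-2-iodopent-2-enoate | O=C[C@@H]1O[C@]1(C)C[C@H](O[Si](C)(C)C(C)(C)C)/C=C(\I)C(=O)OC | intermediate
13 | (S)-but-3-ene-1,2-diol | C=C[C@H](O)CO | starting material
14 | 2-(bromomethyl)acrylic acid | C=C(CBr)C(=O)O | starting material
15 | (S)-2-hydroxybut-3-en-1-yl 2-(bromomethyl)acrylate | C=C[C@H](O)COC(=O)C(=C)CBr | intermediate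
16 | (S)-2-(triethylsilyloxy)but-3-en-1-yl 2-(bromomethyl)acrylate | C=C[C@H](O[Si](CC)(CC)CC)COC(=O)C(=C)CBr | intermediate
17 | (S)-3-(bromomethyl)-5-(triethylsilyloxy)-5,6-dihydro-2H-pyran-2-one | BrCC1=C[C@H](O[Si](CC)(CC)CC)COC1=O | intermediate
18 | (2S,4R,5S,6S,7S,8S)-δ-lactone adduct: 3-methylene-5-(TES-oxy)tetrahydropyran-2-one (O9–C12 lactone) carrying at C7 the C6 carbinol, the 4,5-epoxide, 2-OTBS and the (Z)-2-iodoenoate | C=C1C(=O)OC[C@@H](O[Si](CC)(CC)CC)[C@@H]1[C@H](O)[C@@H]1O[C@]1(C)C[C@H](O[Si](C)(C)C(C)(C)C)/C=C(\I)C(=O)OC | intermediate (not isolated)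
19 | (2S,4R,5S,6S,7S,8S)-6,12-olide (trans α-methylene-γ-butyrolactone) with 9-OH, 8-OTES, 4,5-epoxide, 2-OTBS, (Z)-2-iodoenoate | OC[C@@H](O[Si](CC)(CC)CC)[C@H]1C(=C)C(=O)O[C@@H]1[C@@H]1O[C@]1(C)C[C@H](O[Si](C)(C)C(C)(C)C)/C=C(\I)C(=O)OC | intermediate
20 | (2S,4R,5S,6S,7R,8S)-6,12-olide 8,9-diol | OC[C@@H](O)[C@H]1C(=C)C(=O)O[C@@H]1[C@@H]1O[C@]1(C)C[C@H](O[Si](C)(C)C(C)(C)C)/C=C(\I)C(=O)OC | intermediate
21 | (2S,4R,5S,6S,7R,8S)-6,12-olide with 9-OTES and 8-OH | CC[Si](CC)(CC)OC[C@@H](O)[C@H]1C(=C)C(=O)O[C@@H]1[C@@H]1O[C@]1(C)C[C@H](O[Si](C)(C)C(C)(C)C)/C=C(\I)C(=O)OC | intermediate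
22 | angelic acid, (Z)-2-methylbut-2-enoic acid | C/C=C(/C)C(=O)O | starting material
23 | angelic 2,4,6-trichlorobenzoic anhydride | C/C=C(/C)C(=O)OC(=O)c1c(Cl)cc(Cl)cc1Cl | intermediate (not isolated)
24 | (2S,4R,5S,6S,7R,8S)-8-O-angeloyl 6,12-olide with 9-OTES | CC[Si](CC)(CC)OC[C@@H](OC(=O)/C(C)=C\C)[C@H]1C(=C)C(=O)O[C@@H]1[C@@H]1O[C@]1(C)C[C@H](O[Si](C)(C)C(C)(C)C)/C=C(\I)C(=O)OC | intermediate
25 | (2S,4R,5S,6S,7R,8S)-8-O-angeloyl 6,12-olide 9-ol | OC[C@@H](OC(=O)/C(C)=C\C)[C@H]1C(=C)C(=O)O[C@@H]1[C@@H]1O[C@]1(C)C[C@H](O[Si](C)(C)C(C)(C)C)/C=C(\I)C(=O)OC | intermediate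
26 | (2S,4R,5S,6S,7S,8S)-seco-aldehyde (C9 aldehyde, 8-O-angeloyl, 6,12-olide, 4,5-epoxide, 2-OTBS, (Z)-2-iodoenoate) | O=C[C@@H](OC(=O)/C(C)=C\C)[C@H]1C(=C)C(=O)O[C@@H]1[C@@H]1O[C@]1(C)C[C@H](O[Si](C)(C)C(C)(C)C)/C=C(\I)C(=O)OC | intermediate
27 | (2S,4R,5S,6S,7R,8S,9S)-ten-membered C9 alcohol (2-O-TBS, 9-deacetyl target) | C=C1C(=O)O[C@H]2[C@H]1[C@H](OC(=O)/C(C)=C\C)[C@@H](O)/C(C(=O)OC)=C\[C@@H](O[Si](C)(C)C(C)(C)C)C[C@@]1(C)O[C@@H]21 | intermediate
28 | (2S,4R,5S,6S,7R,8S,9S)-9-O-acetyl-2-O-TBS target | C=C1C(=O)O[C@H]2[C@H]1[C@H](OC(=O)/C(C)=C\C)[C@@H](OC(C)=O)/C(C(=O)OC)=C\[C@@H](O[Si](C)(C)C(C)(C)C)C[C@@]1(C)O[C@@H]21 | intermediate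
29 | CNP0278274.1 (2S,4R,5S,6S,7R,8S,9S) | C=C1C(=O)O[C@H]2[C@H]1[C@H](OC(=O)/C(C)=C\C)[C@@H](OC(C)=O)/C(C(=O)OC)=C\[C@@H](O)C[C@@]1(C)O[C@@H]21 | target

**Step count**

Total: 22 steps. Longest linear sequence: 19 steps (steps 1–10, then 14–22); the allyl partner 17 takes 3 steps (11–13).

**Steps most likely to fail**

Step 20 (ring closure). The vinylchromium may add to the wrong face of the C9 aldehyde, because an open-chain Felkin–Anh preference of the α-acyloxy aldehyde would favour the 8,9-erythro product; oligomerisation may also compete. The fallback sets out from 26 and does not try to steer the face. Cyclisation under the same regime would then give mainly the C9-epimeric alcohol F1. Mitsunobu reaction of F1 with acetic acid (PPh3, DIAD, toluene, 0 °C) should invert C9 and install the acetate in one operation; direct displacement is expected because C1 is a hindered ring carbon next to the silyloxy centre. The fallback comes back to the route at 28.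

Step 14 (Barbier coupling and acyl shift). The aldehyde may approach the dihydropyranone with poor facial discrimination, the allylindium may lose silyloxide from C8 (aromatisation toward a 2-pyranone), or the acyl shift may stall. The fallback sets out from 12 and builds the lactone in two stages by known butenolide chemistry.
- Indium-mediated allylation of 12 with methyl 2-(bromomethyl)acrylate (THF/H2O) should give the Felkin–Anh hydroxy ester F2, which lactonises with PPTS to the α-methylene lactone F3.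
- Bromine addition to the exocyclic alkene gives the dibromide F4, and triethylamine removes HBr to give the 3-(bromomethyl)butenolide F5.
- Indium-mediated allylation of (triethylsilyloxy)acetaldehyde with F5 should add anti to the C6 substituent (trans lactone) and, through the chair transition state, give the 8-epi alcohol F6.
- Mitsunobu esterification of F6 with angelic acid (PPh3, DIAD) should invert C8 and install the angelate, coming back to the route at 24.

Step 17 (angeloylation). The angelate may isomerise to the tiglate under the warm basic conditions, or the free 8-OH may shift the lactone before it is acylated. The fallback sets out from 21 and builds the Z-olefin of the ester on the substrate. Carbodiimide esterification of 21 with 2-[bis(2,2,2-trifluoroethoxy)phosphoryl]propanoic acid gives the phosphonate ester F7. Still–Gennari olefination of F7 with acetaldehyde (KHMDS, 18-crown-6, THF, −78 °C) should form the (Z)-2-methylbut-2-enoate, coming back to the route at 24.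

Further compounds
F1 | step 20 | (2S,4R,5S,6S,7R,8S,9R)-ten-membered C9 alcohol, the C9 epimer of 27 | C=C1C(=O)O[C@H]2[C@H]1[C@H](OC(=O)/C(C)=C\C)[C@H](O)/C(C(=O)OC)=C\[C@@H](O[Si](C)(C)C(C)(C)C)C[C@@]1(C)O[C@@H]21
F2 | step 14 | methyl 2-methylene-4-hydroxy ester from 12 (6S carbinol, 4,5-epoxide, 2-OTBS, (Z)-2-iodoenoate) | C=C(C[C@H](O)[C@@H]1O[C@]1(C)C[C@H](O[Si](C)(C)C(C)(C)C)/C=C(\I)C(=O)OC)C(=O)OC
F3 | step 14 | (6S)-α-methylene-γ-butyrolactone with unsubstituted C7 | C=C1C[C@@H]([C@@H]2O[C@]2(C)C[C@H](O[Si](C)(C)C(C)(C)C)/C=C(\I)C(=O)OC)OC1=O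
F4 | step 14 | 3-bromo-3-(bromomethyl)-γ-butyrolactone (dibromide of F3, mixture at C11) | BrCC1(Br)C[C@@H]([C@@H]2O[C@]2(C)C[C@H](O[Si](C)(C)C(C)(C)C)/C=C(\I)C(=O)OC)OC1=O
F5 | step 14 | (6S)-3-(bromomethyl)furan-2(5H)-one carrying the C1–C5 chain | BrCC1=C[C@@H]([C@@H]2O[C@]2(C)C[C@H](O[Si](C)(C)C(C)(C)C)/C=C(\I)C(=O)OC)OC1=O
F6 | step 14 | (2S,4R,5S,6S,7R,8R)-6,12-olide with 9-OTES and 8-OH, the C8 epimer of 21 | CC[Si](CC)(CC)OC[C@H](O)[C@H]1C(=C)C(=O)O[C@@H]1[C@@H]1O[C@]1(C)C[C@H](O[Si](C)(C)C(C)(C)C)/C=C(\I)C(=O)OC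
F7 | step 17 | 8-O-{2-[bis(2,2,2-trifluoroethoxy)phosphoryl]propanoyl} ester of 21 | CC[Si](CC)(CC)OC[C@@H](OC(=O)C(C)P(=O)(OCC(F)(F)F)OCC(F)(F)F)[C@H]1C(=C)C(=O)O[C@@H]1[C@@H]1O[C@]1(C)C[C@H](O[Si](C)(C)C(C)(C)C)/C=C(\I)C(=O)OC
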